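**Retrosynthetic overview**
- The quinone is unmasked last, by oxidative demethylation of a 2,5-dimethoxyphenyl ring.
- Key disconnection: the ester C–O bond at C-1′. A dynamic kinetic, enantioselective O-acylation of the racemic furyl carbinol installs the senecioate and sets the (S) centre in one operation.
- The racemic carbinol comes from α-selective prenylation of a 5-aryl-3-furaldehyde.
- The aryl–furan bond comes from Suzuki coupling of 5-bromofuran-3-carbaldehyde with (2,5-dimethoxyphenyl)boronic acid.
- No ring is formed: furan and benzene ring are bought intact, and the benzene ring becomes the quinone in the final step.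

Assumption: (S)-benzotetramisole is taken to acylate the (S)-carbinol faster, by analogy with 1-arylalkanols (the arylfuran plays the aryl role); if the sense proves opposite, (R)-benzotetramisole is used.

**Step 1**
Reactants: 1 5-bromofuran-3-carbaldehyde; 2 (2,5-dimethoxyphenyl)boronic acid
Product: 3 5-(2,5-dimethoxyphenyl)furan-3-carbaldehyde
Conditions: Pd(dppf)Cl2·CH2Cl2 (3 mol%), K2CO3 (2 equiv), 1,4-dioxane/H2O 4:1, 85 °C, 4 h
Reagents that add atoms: none
Why: Suzuki–Miyaura coupling; the α-bromofuran undergoes fast oxidative addition and the aldehyde tolerates aqueous carbonate.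

**Step 2**
Reactants: 3 5-(2,5-dimethoxyphenyl)furan-3-carbaldehyde; 4 1-chloro-3-methylbut-2-ene (prenyl chloride)
Product: 5 rac-1-[5-(2,5-dimethoxyphenyl)furan-3-yl]-4-methylpent-3-en-1-ol
Conditions: BaI2, lithium biphenylide (2 equiv), THF, rt, 30 min; 4, −78 °C, 30 min; then 3, −78 °C, 30 min; 1 M HCl quench
Reagents that add atoms: none
Why: Yamamoto allylbarium addition; prenylbarium chloride reacts with aldehydes at its unsubstituted α-terminus at −78 °C, giving the linear homoprenyl carbinol, and the new stereocentre is formed racemic on purpose because step 4 is stereoconvergent.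

**Step 3**
Reactants: 6 3-methylbut-2-enoic acid (senecioic acid); 7 isopropyl chloroformate
Product: 8 isopropyl 3-methylbut-2-enoyl carbonate (mixed carboxylic–carbonic anhydride)
Conditions: Et3N (1.0 equiv), Et2O, −10 °C, 30 min; filter under Ar, concentrate cold, use at once
Reagents that add atoms: none
Why: mixed-anhydride formation, O-acylation of the triethylammonium carboxylate by the chloroformate, as in the mixed-anhydride peptide coupling method.

**Step 4**
Reactants: 5 rac-1-[5-(2,5-dimethoxyphenyl)furan-3-yl]-4-methylpent-3-en-1-ol; 8 isopropyl 3-methylbut-2-enoyl carbonate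
Product: 10 (1S)-1-[5-(2,5-dimethoxyphenyl)furan-3-yl]-4-methylpent-3-en-1-yl 3-methylbut-2-enoate, via furyl ketone 9 (not isolated)
Conditions: (S)-benzotetramisole (5 mol%), (η5-C5Ph5)Ru(CO)2Cl (5 mol%), KOt-Bu (6 mol%), 8 (1.6 equiv, slow addition), toluene/t-amyl alcohol 1:1, 10 °C to rt, 36 h
Reagents that add atoms: none
Why: Proposed new method: a non-enzymatic dynamic kinetic resolution that delivers an α,β-unsaturated ester directly; (S)-benzotetramisole attacks the more electrophilic carboxyl carbonyl of 8 to give a chiral N-senecioyl isothiouronium ion (acyl oxygen held syn to sulfur by the 1,5-S···O contact) while the isopropyl carbonate counter-ion collapses to CO2 and isopropoxide, which serves as the base; the (S)-carbinol, whose arylfuran stacks on the cationic benzothiazolium face with the homoprenyl chain turned away, is acylated much faster than its antipode, and the unreacted (R)-carbinol is racemised continuously through ketone 9 by reversible β-hydride elimination and re-insertion on the ruthenium alkoxide, so all material converges on (S)-10; no carboxylic acid is released that could protonate the ruthenium alkoxide, the β,β-disubstituted acyl group resists conjugate addition, and the ester cannot re-enter the ruthenium cycle; the closest known reactions are isothiourea-catalysed acylative kinetic resolution of aryl alkyl carbinols with anhydrides and the ruthenium/planar-chiral DMAP dynamic kinetic resolution of secondary alcohols with acetyl isopropyl carbonate, neither shown for an isothiourea/ruthenium pair, an enoyl carbonate or a furyl homoprenyl carbinol.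

**Step 5**
Reactants: 10 (1S)-1-[5-(2,5-dimethoxyphenyl)furan-3-yl]-4-methylpent-3-en-1-yl 3-methylbut-2-enoate
Product: 11 (1S)-1-[5-(3,6-dioxocyclohexa-1,4-dien-1-yl)furan-3-yl]-4-methylpent-3-en-1-yl 3-methylbut-2-enoate (target, CNP0314322.1)
Conditions: (NH4)2Ce(NO3)6 (2.5 equiv), MeCN/H2O 2:1, 0 °C, 15 min
Reagents that add atoms: water, O
Why: ceric ammonium nitrate oxidative demethylation of a hydroquinone dimethyl ether, in which the arene radical cation is trapped by water at the two methoxy-bearing carbons and methanol is lost; it is fast at 0 °C and leaves the ester, the alkenes and the stereocentre untouched.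

**Compound list**
1 | 5-bromofuran-3-carbaldehyde | O=Cc1coc(Br)c1 | starting material
2 | (2,5-dimethoxyphenyl)boronic acid | COc1ccc(OC)c(B(O)O)c1 | starting material
3 | 5-(2,5-dimethoxyphenyl)furan-3-carbaldehyde | COc1ccc(OC)c(-c2cc(C=O)co2)c1 | intermediate
4 | 1-chloro-3-methylbut-2-ene (prenyl chloride) | CC(C)=CCCl | starting material
5 | rac-1-[5-(2,5-dimethoxyphenyl)furan-3-yl]-4-methylpent-3-en-1-ol | COc1ccc(OC)c(-c2cc(C(O)CC=C(C)C)co2)c1 | intermediate
6 | 3-methylbut-2-enoic acid (senecioic acid) | CC(C)=CC(=O)O | starting material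
7 | isopropyl chloroformate | CC(C)OC(Cl)=O | starting material
8 | isopropyl 3-methylbut-2-enoyl carbonate | CC(C)=CC(=O)OC(=O)OC(C)C | intermediate
9 | 1-[5-(2,5-dimethoxyphenyl)furan-3-yl]-4-methylpent-3-en-1-one (not isolated) | COc1ccc(OC)c(-c2cc(C(=O)CC=C(C)C)co2)c1 | intermediate
10 | (1S)-1-[5-(2,5-dimethoxyphenyl)furan-3-yl]-4-methylpent-3-en-1-yl 3-methylbut-2-enoate | CC(C)=CC[C@H](OC(=O)C=C(C)C)c1coc(-c2cc(OC)ccc2OC)c1 | intermediate
11 | (1S)-1-[5-(3,6-dioxocyclohexa-1,4-dien-1-yl)furan-3-yl]-4-methylpent-3-en-1-yl 3-methylbut-2-enoate | CC(C)=CC[C@H](OC(=O)C=C(C)C)c1coc(C2=CC(=O)C=CC2=O)c1 | target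

**Step count**
Total steps: 5 (four in the main line plus the one-step preparation of acyl donor 8).
Longest linear sequence: 4 (steps 1, 2, 4, 5).

**Steps most likely to fail**

Step 4 (the proposed new dynamic kinetic acylation). The risks are an unproven catalyst pair, attack of the isothiourea at the wrong carbonyl of 8, a racemic background acylation by the ruthenium alkoxide, and insufficient selectivity. The fallback uses known chemistry, sets out from 5 and comes back at 10. Alcohol 5 is oxidised with Dess–Martin periodinane (NaHCO3, CH2Cl2, 0 °C) to ketone 9, this time isolated. The ketone is reduced with (−)-B-chlorodiisopinocampheylborane (THF, −25 °C, diethanolamine work-up), which gives the (S)-alcohol from aryl alkyl ketones, to (1S)-1-[5-(2,5-dimethoxyphenyl)furan-3-yl]-4-methylpent-3-en-1-ol F2. A Steglich esterification with acid 6 (EDC·HCl, DMAP, CH2Cl2, 0 °C) then gives 10. Here the stereocentre is set by C–H delivery to a ketone and not by acyl transfer.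

Step 2 (α- versus γ-attack of the prenyl metal; handling of activated barium). The fallback sets out from 3 and comes back at 5. Allylmagnesium bromide (THF, −78 °C) gives rac-1-[5-(2,5-dimethoxyphenyl)furan-3-yl]but-3-en-1-ol F1, which has no regiochemical ambiguity. Cross-metathesis with 2-methylbut-2-ene (Grubbs second-generation catalyst 5 mol%, 2-methylbut-2-ene/CH2Cl2, 35 °C) then turns the vinyl terminus into the trisubstituted alkene of 5.

Step 5 (Ce(IV) may attack the electron-rich arylfuran). The fallback sets out from 1 and comes back at 11; it moves the biaryl coupling to the end and unveils the quinone from a para-methoxyphenol with a two-electron oxidant. Aldehyde 1 is prenylated by the step 2 procedure to rac-1-(5-bromofuran-3-yl)-4-methylpent-3-en-1-ol F3. Acylation of F3 with 8 under the step 4 conditions, the slow enantiomer being recycled through 1-(5-bromofuran-3-yl)-4-methylpent-3-en-1-one F4 (not isolated), gives (1S)-1-(5-bromofuran-3-yl)-4-methylpent-3-en-1-yl 3-methylbut-2-enoate F5. Suzuki coupling with commercial (2-hydroxy-5-methoxyphenyl)boronic acid (Pd(dppf)Cl2, K3PO4, dioxane/H2O, 60 °C) gives (1S)-1-[5-(2-hydroxy-5-methoxyphenyl)furan-3-yl]-4-methylpent-3-en-1-yl 3-methylbut-2-enoate F6. PhI(OAc)2 in MeCN/H2O at 0 °C then oxidises the para-methoxyphenol to quinone 11.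

**Further compounds**
F1 | step 2 | rac-1-[5-(2,5-dimethoxyphenyl)furan-3-yl]but-3-en-1-ol | C=CCC(O)c1coc(-c2cc(OC)ccc2OC)c1
F2 | step 4 | (1S)-1-[5-(2,5-dimethoxyphenyl)furan-3-yl]-4-methylpent-3-en-1-ol | CC(C)=CC[C@H](O)c1coc(-c2cc(OC)ccc2OC)c1
F3 | step 5 | rac-1-(5-bromofuran-3-yl)-4-methylpent-3-en-1-ol | CC(C)=CCC(O)c1coc(Br)c1
F4 | step 5 | 1-(5-bromofuran-3-yl)-4-methylpent-3-en-1-one | CC(C)=CCC(=O)c1coc(Br)c1
F5 | step 5 | (1S)-1-(5-bromofuran-3-yl)-4-methylpent-3-en-1-yl 3-methylbut-2-enoate | CC(C)=CC[C@H](OC(=O)C=C(C)C)c1coc(Br)c1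
F6 | step 5 | (1S)-1-[5-(2-hydroxy-5-methoxyphenyl)furan-3-yl]-4-methylpent-3-en-1-yl 3-methylbut-2-enoate | CC(C)=CC[C@H](OC(=O)C=C(C)C)c1coc(-c2cc(OC)ccc2O)c1
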